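The route rests on cutting the ring-fusion bond C5–C10 (labdane numbering) together with C3–C4, which unfolds both carbocycles into one acyclic undecatrienoate. A Lewis-acid-promoted intramolecular Diels–Alder reaction closes this chain again. The (E)-2-methylenoate C4=C5 adds to the diene C10=C1–C2=C3 across the four-atom tether C6–C9. This closes rings A and B in one operation and sets C4, C5 and C10, both quaternary carbons included. The step exploits three features: C5–C10 is common to rings A and B, the C4 ester is cis to H5, and the equatorial C6 oxygen flanks C5, so a single aldol-derived carbinol steers all new centres. The precursor comes from a dienyl methyl ketone and a four-carbon aldehyde ester.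

Key step: step 8

Remark on numbering: labdane numbering is used in the text. C4 carries CH3 and CO2Me, C5 and C10 are the ring-fusion carbons, C6 carries oxygen, C8 carries the exocyclic methylene C17, C9 carries the side chain C11–C16, and C20 is the angular methyl.

Assumption: the (R,R)-bisphosphoramide/SiCl4 system is taken to direct attack to the Re face of aldehyde 4, as for other conjugated aldehydes. If the sense proves opposite, the (S,S)-catalyst is used.

Step 1
Reactants: 1 2,2-dimethoxyacetaldehyde; 2 methyl 2-(triphenylphosphoranylidene)propanoate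
Product: 4 methyl (E)-2-methyl-4-oxobut-2-enoate, via acetal enoate 3 (not isolated)
Conditions: 1 (60 wt % in water), 2, CH2Cl2, rt; then 1 M aq HCl, THF, rt
Reagents that add atoms: water, O
Why: Wittig olefination with a stabilised ylide should give the E-enoate (ester trans to the acetal carbon), and mild hydrolysis of the dimethyl acetal then frees the aldehyde without touching the ester.

Step 2
Reactants: 5 pent-4-yn-2-ol
Product: 7 (E)-4-methylhepta-4,6-dien-2-ol, via alkenylalane 6 (not isolated)
Conditions: Me3Al (3 equiv), Cp2ZrCl2 (0.25 equiv), CH2Cl2, 0 °C to rt; then vinyl bromide (1 M in THF), Pd(PPh3)4 (5 mol %), ZnCl2 (0.2 equiv), rt; aq Rochelle salt work-up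
Reagents that add atoms: trimethylaluminium, C[Al](C)C; vinyl bromide, C=CBr
Why: Zirconium-catalysed carboalumination adds methyl and aluminium syn with aluminium at the terminus, and the Negishi-type palladium-catalysed coupling proceeds with retention, so the trisubstituted alkene is E (CH2 trans to vinyl); the racemic carbinol centre is erased in step 3.

Step 3
Reactants: 7 (E)-4-methylhepta-4,6-dien-2-ol
Product: 8 (E)-4-methylhepta-4,6-dien-2-one
Conditions: Dess–Martin periodinane, CH2Cl2, 0 °C to rt
Reagents that add atoms: none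
Why: Dess–Martin oxidation is mild enough to deliver the β,γ-unsaturated ketone without moving the diene into conjugation with the carbonyl group.

Step 4
Reactants: 8 (E)-4-methylhepta-4,6-dien-2-one; 9 1-bromo-3-methylbut-2-ene (prenyl bromide)
Product: 10 (E)-4-methyl-3-(3-methylbut-2-en-1-yl)hepta-4,6-dien-2-one (racemic)
Conditions: LDA (commercial solution, 1.05 equiv), THF–DMPU, −78 °C; then 9, −78 to −30 °C
Reagents that add atoms: none
Why: Enolate alkylation: the doubly activated C9 methylene is deprotonated in preference to the methyl group and the extended lithium enolate reacts with the allylic bromide at its α-carbon, which keeps the E-diene out of conjugation; C9 is formed racemic and is fixed in step 9.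

Step 5
Reactants: 10 (E)-4-methyl-3-(3-methylbut-2-en-1-yl)hepta-4,6-dien-2-one
Product: 11 trimethyl{[(4E)-4-methyl-3-(3-methylbut-2-en-1-yl)hepta-1,4,6-trien-2-yl]oxy}silane
Conditions: TMSCl (3 equiv) premixed with 10, LDA (1.1 equiv), THF, −78 °C (in situ quench)
Reagents that add atoms: chlorotrimethylsilane, C[Si](C)(C)Cl
Why: Kinetic enolisation with in situ silylation: the C9 methine is now shielded by the prenyl and dienyl branches and cannot align its C–H bond without allylic strain, so the hindered amide base should take a methyl proton and give the terminal silyl enol ether.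

Step 6
Reactants: 11 trimethyl{[(4E)-4-methyl-3-(3-methylbut-2-en-1-yl)hepta-1,4,6-trien-2-yl]oxy}silane; 4 methyl (E)-2-methyl-4-oxobut-2-enoate
Product: 12 methyl (2E,4R,8E)-4-hydroxy-2,8-dimethyl-7-(3-methylbut-2-en-1-yl)-6-oxoundeca-2,8,10-trienoate (both C7 epimers)
Conditions: SiCl4 (1.5 equiv), (R,R)-bisphosphoramide [pentane-1,5-diyl-linked bis(N,N'-dimethyl-1,1'-binaphthyl-2,2'-diamine phosphoramide)] (5 mol %), iPr2NEt (0.2 equiv), CH2Cl2, −78 °C; aq KF/NaHCO3 work-up
Reagents that add atoms: none
Why: Catalytic enantioselective Mukaiyama aldol addition (chiral Lewis base activation of SiCl4), a class that works best with conjugated aldehydes; attack on the Re face of the bound aldehyde sets C6 as R, and 1,2-addition is expected because the β-carbon of the enal is fully substituted.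

Step 7
Reactants: 12 methyl (2E,4R,8E)-4-hydroxy-2,8-dimethyl-7-(3-methylbut-2-en-1-yl)-6-oxoundeca-2,8,10-trienoate
Product: 13 methyl (2E,4R,8E)-4-[(tert-butyldimethylsilyl)oxy]-2,8-dimethyl-7-(3-methylbut-2-en-1-yl)-6-oxoundeca-2,8,10-trienoate (both C7 epimers)
Conditions: TBSOTf (1.2 equiv), 2,6-lutidine, CH2Cl2, −78 °C
Reagents that add atoms: tert-butyldimethylsilyl triflate, CC(C)(C)[Si](C)(C)OS(=O)(=O)C(F)(F)F
Why: O-silylation under weakly basic, cold conditions protects the β-hydroxy ketone without retro-aldol or elimination and installs a bulky, non-chelating group for the facial control needed in step 8.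

Step 8
Reactants: 13 methyl (2E,4R,8E)-4-[(tert-butyldimethylsilyl)oxy]-2,8-dimethyl-7-(3-methylbut-2-en-1-yl)-6-oxoundeca-2,8,10-trienoate
Product: 14 methyl (1S,4aR,8R,8aS)-8-[(tert-butyldimethylsilyl)oxy]-1,4a-dimethyl-5-(3-methylbut-2-en-1-yl)-6-oxo-1,2,4a,5,6,7,8,8a-octahydronaphthalene-1-carboxylate (both C5 epimers; ring position 5 is labdane C9)
Conditions: MeAlCl2 (2.5 equiv), CH2Cl2 (0.01 M), −78 to 0 °C; aq NaHCO3 quench
Reagents that add atoms: none
Why: MeAlCl2 binds the ketone and the ester, lowers the LUMO of the C4=C5 enoate and triggers a concerted, asynchronous, suprafacial [4+2] cycloaddition in which C5–C10 forms ahead of C3–C4, at a temperature where the 1,5-hydrogen shift of the diene and the Cope rearrangement of the 1,5-diene unit cannot compete. The closest known reaction type is the alkylaluminium-chloride-promoted type 1 intramolecular Diels–Alder reaction of undeca-2,8,10-trienoates to trans-fused octalins. Ring A closes as the new cyclohexene of the cycloaddition (alkene at C1=C2), and ring B closes in the fused mode through the four-atom tether C6–C9 held in a chair. C4 follows from the E geometry of the enoate (ester cis to H5, hence ester equatorial and methyl axial), the trans relation of H5 and the C10 methyl follows from the endo placement of the ester on the E-diene, and the absolute sense follows from C6, whose OTBS group stays equatorial because the other face would set it 1,3-diaxial to the C10 methyl. The step needs endo, facial and periselectivity: Lewis acid coordination reinforces endo, the non-chelating silyl ether secures the face, the prenyl alkene is an unactivated spectator, and the tether length allows only the fused regiochemistry. C9 is not touched, so 14 is a pair of C9 epimers.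

Step 9
Reactants: 14 octalone (both C9 epimers)
Product: 15 methyl (1S,4aR,5S,8R,8aS)-8-[(tert-butyldimethylsilyl)oxy]-1,4a-dimethyl-5-(3-methylbut-2-en-1-yl)-6-oxo-1,2,4a,5,6,7,8,8a-octahydronaphthalene-1-carboxylate
Conditions: NaOMe (0.3 equiv), MeOH, 0 °C to rt
Reagents that add atoms: none
Why: Base-mediated epimerisation through the C8–C9 enolate: reprotonation is axial and comes from the face opposite the C10 methyl, the equatorial prenyl epimer is also the thermodynamic one, and the equatorial C6–O bond is poorly aligned with a C7 enolate, which should hold back β-elimination.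

Step 10
Reactants: 15 octalone with equatorial prenyl group
Product: 16 methyl (1S,4aR,5S,8R,8aS)-8-[(tert-butyldimethylsilyl)oxy]-1,4a-dimethyl-5-(3-methylbut-2-en-1-yl)-6-oxodecahydronaphthalene-1-carboxylate
Conditions: H2 (1 atm), RhCl(PPh3)3 (10 mol %), benzene–EtOH, rt
Reagents that add atoms: none
Why: Homogeneous hydrogenation with this rhodium catalyst reduces the cis-disubstituted C1=C2 bond and should leave the trisubstituted prenyl alkene, the ketone and the ester alone.

Step 11
Reactants: 16 decalone
Product: 18 methyl (1S,4aR,5S,8R,8aS)-8-[(tert-butyldimethylsilyl)oxy]-1,4a-dimethyl-5-[(2E)-3-methyl-4-oxobut-2-en-1-yl]-6-oxodecahydronaphthalene-1-carboxylate, via allylic alcohol 17 (not isolated)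
Conditions: SeO2 (0.5 equiv), t-BuOOH (3 equiv), CH2Cl2, 0 °C to rt; crude product, MnO2, CH2Cl2, rt
Reagents that add atoms: tert-butyl hydroperoxide, CC(C)(C)OO; selenium dioxide, O=[Se]=O
Why: SeO2 allylic oxidation (ene reaction, then [2,3]-sigmatropic shift) attacks the methyl group trans to the chain of the only alkene present, which fixes the E geometry at C12=C13, and MnO2 takes the allylic alcohol on to the enal.

Step 12
Reactants: 18 keto enal
Product: 19 methyl (1S,4aS,5R,8R,8aS)-8-[(tert-butyldimethylsilyl)oxy]-1,4a-dimethyl-6-methylidene-5-[(2E)-3-methylpenta-2,4-dien-1-yl]decahydronaphthalene-1-carboxylate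
Conditions: Ph3PCH3Br (5 equiv), KOt-Bu (4.8 equiv), THF, 0 °C; then 18, 0 to 40 °C
Reagents that add atoms: methyltriphenylphosphonium bromide, C[P+](c1ccccc1)(c1ccccc1)c1ccccc1.[Br-]
Why: Double Wittig methylenation: the enal reacts at once to give the diene and the hindered C8 ketone follows on warming; C9 already holds its thermodynamic equatorial configuration, so the basic ylide cannot erode it, and the hindered C4 ester is inert.

Step 13
Reactants: 19 silyl ether triene
Product: 20 methyl (1S,4aS,5R,8R,8aS)-8-hydroxy-1,4a-dimethyl-6-methylidene-5-[(2E)-3-methylpenta-2,4-dien-1-yl]decahydronaphthalene-1-carboxylate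
Conditions: HF·pyridine, pyridine, THF, 0 °C to rt
Reagents that add atoms: none
Why: Fluoride-mediated desilylation in a pyridine-buffered medium avoids a free alkoxide that could lactonise onto the C4 ester and is mild enough for the diene and the exocyclic methylene.

Step 14
Reactants: 20 C6 alcohol
Product: 21 methyl (1S,4aS,5R,8R,8aS)-8-acetoxy-1,4a-dimethyl-6-methylidene-5-[(2E)-3-methylpenta-2,4-dien-1-yl]decahydronaphthalene-1-carboxylate (target)
Conditions: Ac2O, DMAP (cat.), pyridine, rt
Reagents that add atoms: acetic anhydride, CC(=O)OC(C)=O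
Why: DMAP-catalysed acylation of the equatorial secondary alcohol proceeds with retention at C6 and touches no other group.

Compound list
1 | 2,2-dimethoxyacetaldehyde | COC(OC)C=O | starting material
2 | methyl 2-(triphenylphosphoranylidene)propanoate | COC(=O)C(C)=P(c1ccccc1)(c1ccccc1)c1ccccc1 | starting material
3 | methyl (E)-4,4-dimethoxy-2-methylbut-2-enoate (acetal enoate) | COC(=O)/C(C)=C/C(OC)OC | intermediate
4 | methyl (E)-2-methyl-4-oxobut-2-enoate | COC(=O)/C(C)=C/C=O | intermediate
5 | pent-4-yn-2-ol (racemic) | CC(O)CC#C | starting material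
6 | dimethyl[(1E)-4-(dimethylalumanyloxy)-2-methylpent-1-en-1-yl]alumane (alkenylalane) | CC(O[Al](C)C)C/C(C)=C/[Al](C)C | intermediate
7 | (E)-4-methylhepta-4,6-dien-2-ol (racemic) | CC(O)C/C(C)=C/C=C | intermediate
8 | (E)-4-methylhepta-4,6-dien-2-one | CC(=O)C/C(C)=C/C=C | intermediate
9 | 1-bromo-3-methylbut-2-ene (prenyl bromide) | CC(C)=CCBr | starting material
10 | (E)-4-methyl-3-(3-methylbut-2-en-1-yl)hepta-4,6-dien-2-one (racemic) | CC(=O)C(CC=C(C)C)/C(C)=C/C=C | intermediate
11 | trimethyl{[(4E)-4-methyl-3-(3-methylbut-2-en-1-yl)hepta-1,4,6-trien-2-yl]oxy}silane (racemic) | C=C(O[Si](C)(C)C)C(CC=C(C)C)/C(C)=C/C=C | intermediate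
12 | methyl (2E,4R,8E)-4-hydroxy-2,8-dimethyl-7-(3-methylbut-2-en-1-yl)-6-oxoundeca-2,8,10-trienoate (both C7 epimers) | COC(=O)/C(C)=C/[C@H](O)CC(=O)C(CC=C(C)C)/C(C)=C/C=C | intermediate
13 | methyl (2E,4R,8E)-4-[(tert-butyldimethylsilyl)oxy]-2,8-dimethyl-7-(3-methylbut-2-en-1-yl)-6-oxoundeca-2,8,10-trienoate (both C7 epimers) | COC(=O)/C(C)=C/[C@H](O[Si](C)(C)C(C)(C)C)CC(=O)C(CC=C(C)C)/C(C)=C/C=C | intermediate
14 | methyl (1S,4aR,8R,8aS)-8-[(tert-butyldimethylsilyl)oxy]-1,4a-dimethyl-5-(3-methylbut-2-en-1-yl)-6-oxo-1,2,4a,5,6,7,8,8a-octahydronaphthalene-1-carboxylate (both C5 epimers) | CC(C)=CCC1C(=O)C[C@@H](O[Si](C)(C)C(C)(C)C)[C@H]2[C@@]1(C)C=CC[C@]2(C)C(=O)OC | intermediate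
15 | methyl (1S,4aR,5S,8R,8aS)-8-[(tert-butyldimethylsilyl)oxy]-1,4a-dimethyl-5-(3-methylbut-2-en-1-yl)-6-oxo-1,2,4a,5,6,7,8,8a-octahydronaphthalene-1-carboxylate | CC(C)=CC[C@@H]1C(=O)C[C@@H](O[Si](C)(C)C(C)(C)C)[C@H]2[C@@]1(C)C=CC[C@]2(C)C(=O)OC | intermediate
16 | methyl (1S,4aR,5S,8R,8aS)-8-[(tert-butyldimethylsilyl)oxy]-1,4a-dimethyl-5-(3-methylbut-2-en-1-yl)-6-oxodecahydronaphthalene-1-carboxylate | CC(C)=CC[C@@H]1C(=O)C[C@@H](O[Si](C)(C)C(C)(C)C)[C@H]2[C@@]1(C)CCC[C@]2(C)C(=O)OC | intermediate
17 | methyl (1S,4aR,5S,8R,8aS)-8-[(tert-butyldimethylsilyl)oxy]-5-[(2E)-4-hydroxy-3-methylbut-2-en-1-yl]-1,4a-dimethyl-6-oxodecahydronaphthalene-1-carboxylate (allylic alcohol) | OC/C(C)=C/C[C@@H]1C(=O)C[C@@H](O[Si](C)(C)C(C)(C)C)[C@H]2[C@@]1(C)CCC[C@]2(C)C(=O)OC | intermediate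
18 | methyl (1S,4aR,5S,8R,8aS)-8-[(tert-butyldimethylsilyl)oxy]-1,4a-dimethyl-5-[(2E)-3-methyl-4-oxobut-2-en-1-yl]-6-oxodecahydronaphthalene-1-carboxylate | O=C/C(C)=C/C[C@@H]1C(=O)C[C@@H](O[Si](C)(C)C(C)(C)C)[C@H]2[C@@]1(C)CCC[C@]2(C)C(=O)OC | intermediate
19 | methyl (1S,4aS,5R,8R,8aS)-8-[(tert-butyldimethylsilyl)oxy]-1,4a-dimethyl-6-methylidene-5-[(2E)-3-methylpenta-2,4-dien-1-yl]decahydronaphthalene-1-carboxylate | C=C/C(C)=C/C[C@@H]1C(=C)C[C@@H](O[Si](C)(C)C(C)(C)C)[C@H]2[C@@]1(C)CCC[C@]2(C)C(=O)OC | intermediate
20 | methyl (1S,4aS,5R,8R,8aS)-8-hydroxy-1,4a-dimethyl-6-methylidene-5-[(2E)-3-methylpenta-2,4-dien-1-yl]decahydronaphthalene-1-carboxylate | C=C/C(C)=C/C[C@@H]1C(=C)C[C@@H](O)[C@H]2[C@@]1(C)CCC[C@]2(C)C(=O)OC | intermediate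
21 | methyl (1S,4aS,5R,8R,8aS)-8-acetoxy-1,4a-dimethyl-6-methylidene-5-[(2E)-3-methylpenta-2,4-dien-1-yl]decahydronaphthalene-1-carboxylate | C=C/C(C)=C/C[C@@H]1C(=C)C[C@@H](OC(C)=O)[C@H]2[C@@]1(C)CCC[C@]2(C)C(=O)OC | target

Total step count: 14. Longest linear sequence: 13 steps (steps 2 to 14, from 5).

Steps most likely to fail

Step 8. The cycloaddition may stall. The fully substituted diene terminus C10 populates the s-cis form poorly, and a 2-methylenoate is only a moderate dienophile. Forcing the reaction with more Lewis acid or heat invites loss of the silyl group, cationic attack by the prenyl alkene, or a sigmatropic shift of the diene.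
- The fallback raises the activation of the dienophile and sets out from 13.
- Full reduction with DIBAL-H (CH2Cl2, −78 °C) gives the silyloxy triene diol F1.
- Double Dess–Martin oxidation gives the keto enal F2.
- The far more electrophilic enal of F2 should cyclise with Me2AlCl at −78 to −20 °C through the same endo chair transition state to the octalone carbaldehyde F3.
- Pinnick oxidation (NaClO2, NaH2PO4, 2-methylbut-2-ene) gives the octalone carboxylic acid F4, and methylation with TMSCHN2 comes back to the route at 14.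

Step 9. Enolisation toward the hindered C9 may be slower than enolisation toward C7, so loss of the silyloxy group by β-elimination may outrun the epimerisation.
- The fallback fixes C9 before the cycloaddition and sets out from 13.
- The two C9 epimers are separated by chromatography into the (7S)-trienoate F5 and the (7R)-trienoate F6.
- F6 is re-equilibrated with catalytic DBU in CH2Cl2 and recycled. An amine base suffices because this C–H bond is activated by both the ketone and the diene, and C7 stays untouched.
- F5 alone is cyclised under the conditions of step 8, which do not touch C9, and comes back to the route at 15.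

Step 12. The basic ylide may enolise the hindered C8 ketone instead of adding to it, and prolonged warming may trigger β-elimination of the silyloxy group.
- The fallback sets out from 18.
- One equivalent of Ph3P=CH2 at −78 °C converts only the aldehyde and gives the dienyl ketone F7.
- The weakly basic reagent from Me3SiCH2Li and CeCl3 (THF, −78 °C) adds to the ketone to give the β-hydroxysilane F8.
- HF in aqueous MeCN then effects Peterson elimination and cleavage of the silyl ether in one operation and comes back to the route at 20.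

Further compounds
F1 | step 8 | (2E,4R,8E)-4-[(tert-butyldimethylsilyl)oxy]-2,8-dimethyl-7-(3-methylbut-2-en-1-yl)undeca-2,8,10-triene-1,6-diol (epimers at C6 and C7) | OC/C(C)=C/[C@H](O[Si](C)(C)C(C)(C)C)CC(O)C(CC=C(C)C)/C(C)=C/C=C
F2 | step 8 | (2E,4R,8E)-4-[(tert-butyldimethylsilyl)oxy]-2,8-dimethyl-7-(3-methylbut-2-en-1-yl)-6-oxoundeca-2,8,10-trienal (both C7 epimers) | O=C/C(C)=C/[C@H](O[Si](C)(C)C(C)(C)C)CC(=O)C(CC=C(C)C)/C(C)=C/C=C
F3 | step 8 | (1S,4aR,8R,8aS)-8-[(tert-butyldimethylsilyl)oxy]-1,4a-dimethyl-5-(3-methylbut-2-en-1-yl)-6-oxo-1,2,4a,5,6,7,8,8a-octahydronaphthalene-1-carbaldehyde (both C5 epimers) | CC(C)=CCC1C(=O)C[C@@H](O[Si](C)(C)C(C)(C)C)[C@H]2[C@@]1(C)C=CC[C@]2(C)C=O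
F4 | step 8 | (1S,4aR,8R,8aS)-8-[(tert-butyldimethylsilyl)oxy]-1,4a-dimethyl-5-(3-methylbut-2-en-1-yl)-6-oxo-1,2,4a,5,6,7,8,8a-octahydronaphthalene-1-carboxylic acid (both C5 epimers) | CC(C)=CCC1C(=O)C[C@@H](O[Si](C)(C)C(C)(C)C)[C@H]2[C@@]1(C)C=CC[C@]2(C)C(=O)O
F5 | step 9 | methyl (2E,4R,7S,8E)-4-[(tert-butyldimethylsilyl)oxy]-2,8-dimethyl-7-(3-methylbut-2-en-1-yl)-6-oxoundeca-2,8,10-trienoate | COC(=O)/C(C)=C/[C@H](O[Si](C)(C)C(C)(C)C)CC(=O)[C@@H](CC=C(C)C)/C(C)=C/C=C
F6 | step 9 | methyl (2E,4R,7R,8E)-4-[(tert-butyldimethylsilyl)oxy]-2,8-dimethyl-7-(3-methylbut-2-en-1-yl)-6-oxoundeca-2,8,10-trienoate | COC(=O)/C(C)=C/[C@H](O[Si](C)(C)C(C)(C)C)CC(=O)[C@H](CC=C(C)C)/C(C)=C/C=C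
F7 | step 12 | methyl (1S,4aR,5S,8R,8aS)-8-[(tert-butyldimethylsilyl)oxy]-1,4a-dimethyl-5-[(2E)-3-methylpenta-2,4-dien-1-yl]-6-oxodecahydronaphthalene-1-carboxylate | C=C/C(C)=C/C[C@@H]1C(=O)C[C@@H](O[Si](C)(C)C(C)(C)C)[C@H]2[C@@]1(C)CCC[C@]2(C)C(=O)OC
F8 | step 12 | methyl 8-[(tert-butyldimethylsilyl)oxy]-6-hydroxy-1,4a-dimethyl-5-[(2E)-3-methylpenta-2,4-dien-1-yl]-6-[(trimethylsilyl)methyl]decahydronaphthalene-1-carboxylate (other centres as in F7, ring position 6 undefined) | C=C/C(C)=C/C[C@@H]1C(O)(C[Si](C)(C)C)C[C@@H](O[Si](C)(C)C(C)(C)C)[C@H]2[C@@]1(C)CCC[C@]2(C)C(=O)OC
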